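**Retrosynthetic overview**
1. Target 21 comes from hepta-O-benzyl biflavan 20 by global O-debenzylation.
2. The interflavan C4(upper)–C6(lower) bond comes from anodic C4–H activation of tri-O-benzylguibourtinidol 18 (stored as its hexafluoroisopropyl ether), then Friedel–Crafts attack by tetra-O-benzyl-ent-epifisetinidol 12; C4 is set trans to C3–O.
3. Ring C of each unit is closed last, by CuI-catalysed O1–C8a etherification (retention) of a 1,3-diarylpropan-1-ol; rings A and B are bought as arenes.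
4. C2 of each unit is set from C3 by chelation control: ArMgBr addition to aldehyde 8 (syn, gives 2,3-cis 12) or Zn(BH4)2 reduction of ketone 16 (anti, gives 2,3-trans 18).
5. C3 (S in both units) comes from one building block, methyl (S)-glycidate, opened at CH2 by the ring A Grignard from 3.

Assumption: the C4–O intermediates (19 and the fallback ether) are drawn as their 3,4-trans epimers; either epimer ionises to the same cation, so their C4 configuration does not matter.

**Step 1**
Reactants: 1 3-bromo-4-iodophenol; 2 benzyl bromide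
Product: 3 4-(benzyloxy)-2-bromo-1-iodobenzene
Conditions: BnBr (1.1 equiv), K2CO3, DMF, rt
Reagents that add atoms: benzyl bromide (2), BrCc1ccccc1
Why: Williamson ether synthesis on an unhindered phenoxide; no stereocentre is involved.

**Step 2**
Reactants: 3 4-(benzyloxy)-2-bromo-1-iodobenzene; 4 methyl (2S)-oxirane-2-carboxylate
Product: 6 methyl (2S)-3-[4-(benzyloxy)-2-bromophenyl]-2-hydroxypropanoate, via arylmagnesium chloride 5 (not isolated)
Conditions: iPrMgCl·LiCl (1.05 equiv), THF, −40 °C; then CuI (10 mol %), 4, −40 → −20 °C; aq. NH4Cl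
Reagents that add atoms: methyl (2S)-oxirane-2-carboxylate (4), COC(=O)[C@@H]1CO1
Why: chemoselective iodine–magnesium exchange (C–I over C–Br, kept cold to avoid aryne formation) followed by CuI-catalysed SN2 epoxide opening at the CH2 terminus; the purchased stereocentre is untouched and becomes C3 (S) of both flavan units.

**Step 3**
Reactants: 6 methyl (2S)-3-[4-(benzyloxy)-2-bromophenyl]-2-hydroxypropanoate; 2 benzyl bromide
Product: 7 methyl (2S)-2-(benzyloxy)-3-[4-(benzyloxy)-2-bromophenyl]propanoate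
Conditions: BnBr (1.5 equiv), Ag2O, 4 Å MS, CH2Cl2, rt, dark
Reagents that add atoms: benzyl bromide (2), BrCc1ccccc1
Why: Ag2O-promoted O-benzylation (Purdie-type alkylation) under non-basic conditions leaves the α-centre intact and installs the chelating α-OBn group used for both later stereocontrol steps.

**Step 4**
Reactants: 7 methyl (2S)-2-(benzyloxy)-3-[4-(benzyloxy)-2-bromophenyl]propanoate
Product: 8 (2S)-2-(benzyloxy)-3-[4-(benzyloxy)-2-bromophenyl]propanal
Conditions: iBu2AlH (1.1 equiv), CH2Cl2, −78 °C; aq. KNaC4H4O6 (potassium sodium tartrate); used crude at once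
Reagents that add atoms: none
Why: partial ester reduction that stops at the aluminium hemiacetal at −78 °C (DIBAL reduction); immediate use avoids α-epimerisation of the α-alkoxy aldehyde.

**Step 5**
Reactants: 8 (2S)-2-(benzyloxy)-3-[4-(benzyloxy)-2-bromophenyl]propanal; 9 4-bromo-1,2-bis(benzyloxy)benzene
Product: 11 (1S,2S)-2-(benzyloxy)-1-[3,4-bis(benzyloxy)phenyl]-3-[4-(benzyloxy)-2-bromophenyl]propan-1-ol, via arylmagnesium bromide 10 (not isolated)
Conditions: 9, Mg, THF, 40 °C; then added to 8 + MgBr2·OEt2 (2 equiv), CH2Cl2, −78 °C; aq. NH4Cl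
Reagents that add atoms: 4-bromo-1,2-bis(benzyloxy)benzene (9), Brc1ccc(OCc2ccccc2)c(OCc2ccccc2)c1
Why: Cram-chelate-controlled Grignard addition, in which magnesium bridges C=O and the α-OBn oxygen and the aryl group enters anti to the CH2Ar arm, gives the syn (1S,2S) alcohol (expected ≥10:1), so the new centre is set by C2.

**Step 6**
Reactants: 11 (1S,2S)-2-(benzyloxy)-1-[3,4-bis(benzyloxy)phenyl]-3-[4-(benzyloxy)-2-bromophenyl]propan-1-ol
Product: 12 (2S,3S)-3,7-bis(benzyloxy)-2-[3,4-bis(benzyloxy)phenyl]chromane (tetra-O-benzyl-ent-epifisetinidol; 2,3-cis)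
Conditions: CuI (10 mol %), 3,4,7,8-tetramethyl-1,10-phenanthroline (20 mol %), Cs2CO3 (2 equiv), toluene, 110 °C
Reagents that add atoms: none
Why: intramolecular Ullmann-type C–O coupling closes ring C at O1–C8a; because the aryl carbon is the electrophile the carbinol centre is retained, so syn-11 gives the 2,3-cis (2S,3S) flavan.

**Step 7**
Reactants: 7 methyl (2S)-2-(benzyloxy)-3-[4-(benzyloxy)-2-bromophenyl]propanoate; 13 N,O-dimethylhydroxylamine hydrochloride; 14 4-(benzyloxy)phenylmagnesium bromide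
Product: 16 (2S)-2-(benzyloxy)-1-[4-(benzyloxy)phenyl]-3-[4-(benzyloxy)-2-bromophenyl]propan-1-one, via Weinreb amide 15 (not isolated)
Conditions: 13 (1.5 equiv), iPrMgCl (3.0 equiv), THF, −20 °C; then 14 (3 equiv, THF), −20 → 0 °C; aq. NH4Cl
Reagents that add atoms: 4-(benzyloxy)phenylmagnesium bromide (14), Br[Mg]c1ccc(OCc2ccccc2)cc1; N,O-dimethylhydroxylamine hydrochloride (13), CNOC.Cl
Why: one-pot ester-to-amide-to-ketone sequence (Weinreb ketone synthesis), in which the chloromagnesium amide made from 13 and iPrMgCl turns ester 7 into Weinreb amide 15, whose chelated magnesium tetrahedral adduct with 14 holds until work-up, so the aryl Grignard stops at the ketone, the amine of 13 is released again (it is part of 15 only) and C2 (S) is carried through unchanged.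

**Step 8**
Reactants: 16 (2S)-2-(benzyloxy)-1-[4-(benzyloxy)phenyl]-3-[4-(benzyloxy)-2-bromophenyl]propan-1-one
Product: 17 (1R,2S)-2-(benzyloxy)-1-[4-(benzyloxy)phenyl]-3-[4-(benzyloxy)-2-bromophenyl]propan-1-ol
Conditions: Zn(BH4)2 (from ZnCl2 + NaBH4), Et2O, −30 → 0 °C
Reagents that add atoms: none
Why: chelation-controlled hydride reduction, in which zinc bridges C=O and α-OBn and hydride enters anti to the CH2Ar arm, gives the anti (1R,2S) alcohol (typically >15:1), so the new centre is set by C2.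

**Step 9**
Reactants: 17 (1R,2S)-2-(benzyloxy)-1-[4-(benzyloxy)phenyl]-3-[4-(benzyloxy)-2-bromophenyl]propan-1-ol
Product: 18 (2R,3S)-3,7-bis(benzyloxy)-2-[4-(benzyloxy)phenyl]chromane (tri-O-benzylguibourtinidol; 2,3-trans)
Conditions: CuI (10 mol %), 3,4,7,8-tetramethyl-1,10-phenanthroline (20 mol %), Cs2CO3 (2 equiv), toluene, 110 °C
Reagents that add atoms: none
Why: the same Ullmann-type ring C closure with retention at the carbinol carbon converts anti-17 into the 2,3-trans (2R,3S) flavan.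

**Step 10**
Reactants: 18 (2R,3S)-3,7-bis(benzyloxy)-2-[4-(benzyloxy)phenyl]chromane; 12 (2S,3S)-3,7-bis(benzyloxy)-2-[3,4-bis(benzyloxy)phenyl]chromane
Product: 20 hepta-O-benzyl guibourtinidol-(4α→6)-ent-epifisetinidol, via C4 hexafluoroisopropyl ether 19 (not isolated)
Conditions: undivided cell, BDD anode, Pt cathode, 18 (0.05 M), Bu4NPF6 (0.1 M), iPr2NEt (0.2 equiv), CH2Cl2/(CF3)2CHOH 2:1, 0 °C, 5 mA cm−2, 2.2 F mol−1; current off; then 12 (3 equiv, excess recovered), TfOH (0.4 equiv), −40 → −20 °C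
Reagents that add atoms: tetra-O-benzyl-ent-epifisetinidol (12), C(c1ccccc1)Oc1ccc2c(c1)O[C@@H](c1ccc(OCc3ccccc3)c(OCc3ccccc3)c1)[C@@H](OCc1ccccc1)C2; 1,1,1,3,3,3-hexafluoropropan-2-ol, OC(C(F)(F)F)C(F)(F)F
Why: Proposed new method: an anodic cross-dehydrogenative interflavan coupling in which ring A of 18 (the most easily oxidised arene) is oxidised to its radical cation and loses the aligned benzylic C4–H proton and a second electron to give the O1/O7-stabilised C4 cation, which hexafluoroisopropoxide captures as ether 19 (deactivated towards over-oxidation, never exposed to the anode together with the equally oxidisable 12, and the only compound that holds the fluorinated alcohol, which is released again); acid then re-ionises 19 and C6 of 12 (para to O1, ortho to 7-OBn, while C8 is flanked by two oxygens) attacks in a Friedel–Crafts step anti to the 3-OBn group of the half-chair cation, setting C4 as 4α (3,4-trans, expected ≥5:1) by substrate control from C3; the closest known reaction types are anodic benzylic C–H etherification of simple alkylanisoles in fluorinated alcohols followed by benzyl–aryl coupling, and the quinone-oxidant then Lewis-acid C4 activation of benzylated flavan-3-ols.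

**Step 11**
Reactants: 20 hepta-O-benzyl guibourtinidol-(4α→6)-ent-epifisetinidol
Product: 21 guibourtinidol-(4α→6)-ent-epifisetinidol (CNP0243811.1)
Conditions: H2 (1 atm), Pd(OH)2/C, THF/MeOH/H2O 20:1:1, rt
Reagents that add atoms: none
Why: catalytic hydrogenolysis cleaves all seven benzyl ethers (five aryl, two alkyl) under neutral conditions that leave the interflavan C–C bond and all five stereocentres untouched.

**Compound list**
1 | 3-bromo-4-iodophenol | Oc1ccc(I)c(Br)c1 | starting material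
2 | benzyl bromide | BrCc1ccccc1 | starting material
3 | 4-(benzyloxy)-2-bromo-1-iodobenzene | Brc1cc(OCc2ccccc2)ccc1I | intermediate
4 | methyl (2S)-oxirane-2-carboxylate (methyl (S)-glycidate) | COC(=O)[C@@H]1CO1 | starting material
5 | [4-(benzyloxy)-2-bromophenyl]magnesium chloride (formed in the flask) | Cl[Mg]c1ccc(OCc2ccccc2)cc1Br | intermediate
6 | methyl (2S)-3-[4-(benzyloxy)-2-bromophenyl]-2-hydroxypropanoate | COC(=O)[C@@H](O)Cc1ccc(OCc2ccccc2)cc1Br | intermediate
7 | methyl (2S)-2-(benzyloxy)-3-[4-(benzyloxy)-2-bromophenyl]propanoate | COC(=O)[C@@H](OCc1ccccc1)Cc1ccc(OCc2ccccc2)cc1Br | intermediate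
8 | (2S)-2-(benzyloxy)-3-[4-(benzyloxy)-2-bromophenyl]propanal | O=C[C@@H](OCc1ccccc1)Cc1ccc(OCc2ccccc2)cc1Br | intermediate
9 | 4-bromo-1,2-bis(benzyloxy)benzene | Brc1ccc(OCc2ccccc2)c(OCc2ccccc2)c1 | starting material
10 | [3,4-bis(benzyloxy)phenyl]magnesium bromide (formed in the flask) | Br[Mg]c1ccc(OCc2ccccc2)c(OCc2ccccc2)c1 | intermediate
11 | (1S,2S)-2-(benzyloxy)-1-[3,4-bis(benzyloxy)phenyl]-3-[4-(benzyloxy)-2-bromophenyl]propan-1-ol (syn) | O[C@@H](c1ccc(OCc2ccccc2)c(OCc2ccccc2)c1)[C@@H](OCc1ccccc1)Cc1ccc(OCc2ccccc2)cc1Br | intermediate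
12 | (2S,3S)-3,7-bis(benzyloxy)-2-[3,4-bis(benzyloxy)phenyl]chromane (tetra-O-benzyl-ent-epifisetinidol, 2,3-cis) | C(c1ccccc1)Oc1ccc2c(c1)O[C@@H](c1ccc(OCc3ccccc3)c(OCc3ccccc3)c1)[C@@H](OCc1ccccc1)C2 | intermediate
13 | N,O-dimethylhydroxylamine hydrochloride | CNOC.Cl | starting material
14 | 4-(benzyloxy)phenylmagnesium bromide (commercial THF solution) | Br[Mg]c1ccc(OCc2ccccc2)cc1 | starting material
15 | (2S)-2-(benzyloxy)-3-[4-(benzyloxy)-2-bromophenyl]-N-methoxy-N-methylpropanamide (formed in the flask) | CON(C)C(=O)[C@@H](OCc1ccccc1)Cc1ccc(OCc2ccccc2)cc1Br | intermediate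
16 | (2S)-2-(benzyloxy)-1-[4-(benzyloxy)phenyl]-3-[4-(benzyloxy)-2-bromophenyl]propan-1-one | O=C(c1ccc(OCc2ccccc2)cc1)[C@@H](OCc1ccccc1)Cc1ccc(OCc2ccccc2)cc1Br | intermediate
17 | (1R,2S)-2-(benzyloxy)-1-[4-(benzyloxy)phenyl]-3-[4-(benzyloxy)-2-bromophenyl]propan-1-ol (anti) | O[C@H](c1ccc(OCc2ccccc2)cc1)[C@@H](OCc1ccccc1)Cc1ccc(OCc2ccccc2)cc1Br | intermediate
18 | (2R,3S)-3,7-bis(benzyloxy)-2-[4-(benzyloxy)phenyl]chromane (tri-O-benzylguibourtinidol, 2,3-trans) | C(c1ccccc1)Oc1ccc2c(c1)O[C@H](c1ccc(OCc3ccccc3)cc1)[C@@H](OCc1ccccc1)C2 | intermediate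
19 | (2R,3S,4R)-3,7-bis(benzyloxy)-2-[4-(benzyloxy)phenyl]-4-[(1,1,1,3,3,3-hexafluoropropan-2-yl)oxy]chromane (formed in the flask, drawn 3,4-trans) | C(c1ccccc1)Oc1ccc2c(c1)O[C@H](c1ccc(OCc3ccccc3)cc1)[C@@H](OCc1ccccc1)[C@@H]2OC(C(F)(F)F)C(F)(F)F | intermediate
20 | hepta-O-benzyl guibourtinidol-(4α→6)-ent-epifisetinidol: upper unit 2R,3S with 4α-aryl (2,3-trans-3,4-trans), lower unit 2S,3S (2,3-cis), bond from C4 of the upper unit to C6 of the lower unit | O(Cc5ccccc5)c1ccc([C@H]2Oc3cc(OCc5ccccc5)ccc3[C@@H](c3cc4c(cc3OCc5ccccc5)O[C@@H](c3ccc(OCc5ccccc5)c(OCc5ccccc5)c3)[C@@H](OCc5ccccc5)C4)[C@@H]2OCc5ccccc5)cc1 | intermediate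
21 | (2R,3S,4R)-4-[(2S,3S)-2-(3,4-dihydroxyphenyl)-3,7-dihydroxy-3,4-dihydro-2H-chromen-6-yl]-2-(4-hydroxyphenyl)-3,4-dihydro-2H-chromene-3,7-diol (guibourtinidol-(4α→6)-ent-epifisetinidol) | Oc1ccc([C@H]2Oc3cc(O)ccc3[C@@H](c3cc4c(cc3O)O[C@@H](c3ccc(O)c(O)c3)[C@@H](O)C4)[C@@H]2O)cc1 | target

**Totals**
Total step count: 11. Longest linear sequence: 8 steps (steps 1, 2, 3, 7, 8, 9, 10, 11; the branch through steps 1, 2, 3, 4, 5, 6, 10, 11 is equally long).

**Three steps most likely to fail, with fallbacks**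

Step 10 (the proposed electrochemical coupling). Risks are competing oxidation of benzyl ethers or ring B, self-condensation of 18, and incomplete 4α or C6 selectivity. The fallback sets out from 18 and comes back at 20 using the established two-stage chemical sequence. DDQ (1.5 equiv) with 2-ethoxyethanol in CH2Cl2 at rt gives the isolable C4 ether (2R,3S,4R)-3,7-bis(benzyloxy)-2-[4-(benzyloxy)phenyl]-4-(2-ethoxyethoxy)chromane F1 (either C4 epimer is usable). F1 is then condensed with 12 (3 equiv) under TMSOTf (0.1 equiv) in CH2Cl2 at −78 °C to give 20.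

Step 2 (opening of the glycidate by the hindered ortho-bromoaryl magnesium reagent). Risks are attack at the ester carbonyl, slow opening at the temperatures the reagent tolerates, and aryne formation on warming. The fallback sets out from 3 and comes back at 7, replacing the ester-bearing epoxide by a robust ester-free one and adjusting the oxidation state afterwards. The same reagent 5 opens purchased (2S)-2-[(trityloxy)methyl]oxirane (C(c1ccccc1)(c1ccccc1)(c1ccccc1)OC[C@@H]1CO1) under CuI (10 mol %) in THF at −30 → 0 °C to give (2S)-1-[4-(benzyloxy)-2-bromophenyl]-3-(trityloxy)propan-2-ol F2. NaH and benzyl bromide 2 in THF/DMF give the benzyl ether 4-(benzyloxy)-1-[(2S)-2-(benzyloxy)-3-(trityloxy)propyl]-2-bromobenzene F3. Catalytic TsOH in MeOH/CH2Cl2 removes the trityl group to give (2S)-2-(benzyloxy)-3-[4-(benzyloxy)-2-bromophenyl]propan-1-ol F4. TEMPO (cat.) with PhI(OAc)2 in MeCN/H2O oxidises F4 to (2S)-2-(benzyloxy)-3-[4-(benzyloxy)-2-bromophenyl]propanoic acid F5, and MeI with K2CO3 in DMF returns to ester 7.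

Step 7 (telescoped ester to Weinreb amide to ketone). Risks are incomplete amidation, over-addition, and partial α-epimerisation under the excess of basic magnesium reagents. The fallback sets out from 8 and comes back at 16, going through the alcohol oxidation level instead. Addition of 14 to aldehyde 8 in THF at −78 °C, where no stereocontrol is needed, gives the C1-epimeric alcohols (2S)-2-(benzyloxy)-1-[4-(benzyloxy)phenyl]-3-[4-(benzyloxy)-2-bromophenyl]propan-1-ol F6. Dess–Martin periodinane in CH2Cl2 at rt oxidises both epimers to ketone 16.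

**Further compounds**
F1 | step 10 | (2R,3S,4R)-3,7-bis(benzyloxy)-2-[4-(benzyloxy)phenyl]-4-(2-ethoxyethoxy)chromane | C(c1ccccc1)Oc1ccc2c(c1)O[C@H](c1ccc(OCc3ccccc3)cc1)[C@@H](OCc1ccccc1)[C@@H]2OCCOCC
F2 | step 2 | (2S)-1-[4-(benzyloxy)-2-bromophenyl]-3-(trityloxy)propan-2-ol | C(c1ccccc1)(c1ccccc1)(c1ccccc1)OC[C@@H](O)Cc1ccc(OCc2ccccc2)cc1Br
F3 | step 2 | 4-(benzyloxy)-1-[(2S)-2-(benzyloxy)-3-(trityloxy)propyl]-2-bromobenzene | C(c1ccccc1)(c1ccccc1)(c1ccccc1)OC[C@@H](OCc1ccccc1)Cc1ccc(OCc2ccccc2)cc1Br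
F4 | step 2 | (2S)-2-(benzyloxy)-3-[4-(benzyloxy)-2-bromophenyl]propan-1-ol | OC[C@@H](OCc1ccccc1)Cc1ccc(OCc2ccccc2)cc1Br
F5 | step 2 | (2S)-2-(benzyloxy)-3-[4-(benzyloxy)-2-bromophenyl]propanoic acid | OC(=O)[C@@H](OCc1ccccc1)Cc1ccc(OCc2ccccc2)cc1Br
F6 | step 7 | (2S)-2-(benzyloxy)-1-[4-(benzyloxy)phenyl]-3-[4-(benzyloxy)-2-bromophenyl]propan-1-ol (mixture of C1 epimers) | OC(c1ccc(OCc2ccccc2)cc1)[C@@H](OCc1ccccc1)Cc1ccc(OCc2ccccc2)cc1Br
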